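The runs come from a simulation for substances that don't exist; the scatter is artificial.

How much E stands in this flask within the time allowed, and when is that moment?

1. the moment within 25 h at which there is most E
2. the amount of E, in percent of the Q and L together charged, at that time

| flask | Q | L | J | D | remark | time |
|---|---|---|---|---|---|---|
| north-east | 46 mM | 46 mM | 1.2 equiv | 6.7 mol% | run made earlier |  |
| north-west | 46 mM | 46 mM | 1.2 equiv | 15 mol% | run made earlier |  |
| flask | 46 mM | 46 mM | 1.20 equiv | 10 mol% |  | 25 h |

| run | time / h | E / % | Q / % |
|---|---|---|---|
| north-east | 6.00 | 2.6 | 46.8 |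
| north-east | 8.00 | 4.9 | 45.3 |
| north-east | 12.0 | 9.2 | 41.5 |
| north-east | 15.0 | 9.9 | 40.1 |
| north-west | 6.00 | 7.1 | 43.0 |
| north-west | 8.00 | 9.2 | 39.6 |
| north-west | 12.0 | 14.4 | 34.9 |
| north-west | 15.0 | 17.2 | 33.0 |

(scatter of a reading: 0.5 percentage points)

- Z is single-handed; Q and L are mirror images of each other, charged as a racemate, each of them at the stated concentration

We put the times in order, fastest first. In the north-west run, Q and E add up to 50.2% at the last reading, so the loss of Q tracks E.

Between 6.00 h and 15.0 h, ln c_Q falls at 0.0172 h⁻¹ in north-east and 0.0294 h⁻¹ in north-west.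

The first rung is a start delay. Extending each of these lines back to the charge of Q gives 2.15 h in north-east and 0.872 h in north-west, so we take 1.51 h.

The next rung is the loss of Q. Scaling each slope by its loading of D and averaging gives 0.0226 h⁻¹ for this flask. Our carried quantity is the working half-life of Q, a pseudo-first-order time: ln 2 over that constant, which is 30.6 h.

The time allowed, 25 h, is shorter than this half-life and far longer than the delay. We therefore expect E still rising at the end of this flask, with 20.6%. The late north-east rise of 0.7 percentage points looks like a stall, but it rests on one step of readings with scatter 0.5 points, so we assume no ceiling.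

The forecast says 15% at 25 h, on a plateau, “suggesting the catalyst dies after limited turnover”. Our figure is higher.

This flask gives 20.2% at 25.0 h.

    Z ⇌ X (K = 1.40, k = 0.110 h⁻¹)
    J + Z + Q → Z + E (k = 330 L² mol⁻² h⁻¹)
    D → Z (k = 0.0940 h⁻¹)
    J + Z + L → Z + G (k = 160 L² mol⁻² h⁻¹)

In this flask, the half-life of Q by its step with J and Z is 27 h at 11.3 h and 40 h at 25.0 h, which is longer than the time allowed. At that end, 60% of the charged Q is still there. For a neighbour, the same flask with 3.00 equiv of J, we scale our half-life by the charges of J to 12.3 h. With the same delay this gives 36.8% of E. That neighbour holds 37.5% of E at 25.0 h.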